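The earlier runs and the new flask stem from a simulated flask for substances that don't exist, and the scatter is random.

The east run stops at 40.0 h with side product at 41 %, yet the flasks asked about hold the same charge of starting material and run to 3.0 d.

| flask | starting material | reagent | remark | time |
|---|---|---|---|---|
| east | 0.091 M | 1.1 equiv | run made earlier |  |
| north | 0.13 M | 1.1 equiv | run made earlier |  |
| south | 0.20 M | 1.1 equiv | run made earlier |  |
| south-west | 0.091 M | 2.2 equiv | run made earlier |  |
| red | 0.091 M | 1.10 equiv (fed, over 30 h) | all else is in the flask from the start; the feed brings no volume worth counting | 3.0 d |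
| amber | 0.091 M (fed, over 30 h) | 1.10 equiv | all else is in the flask from the start; the feed brings no volume worth counting | 3.0 d |
| blue | 0.091 M | 1.10 equiv | everything together at the start | 3.0 d |

east run (percent of the starting material charged)

| time / h | side product / % | target / % |
|---|---|---|
| 2.50 | 3 | 0 |
| 6.00 | 3 | 4 |
| 12.0 | 13 | 10 |
| 20.0 | 23 | 17 |
| 25.0 | 25 | 15 |
| 30.0 | 34 | 22 |
| 40.0 | 41 | 22 |

north run (percent of the starting material charged)

| time / d | side product / % | target / % |
|---|---|---|
| 0.417 | 10 | 13 |
| 0.833 | 23 | 19 |
| 1.25 | 33 | 20 |
| 1.67 | 44 | 19 |
| 2.00 | 55 | 17 |
| 2.50 | 58 | 16 |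
| 3.00 | 66 | 13 |

south run (percent of the starting material charged)

| time / d | side product / % | target / % |
|---|---|---|
| 0.167 | 3 | 4 |
| 0.500 | 16 | 18 |
| 0.833 | 31 | 22 |
| 1.25 | 38 | 23 |
| 1.67 | 48 | 24 |
| 2.50 | 64 | 18 |
| 3.00 | 66 | 13 |

south-west run (percent of the starting material charged)

| time / d | side product / % | target / % |
|---|---|---|
| 0.250 | 8 | 11 |
| 0.417 | 16 | 16 |
| 0.833 | 32 | 26 |
| 1.67 | 54 | 24 |
| 3.00 | 70 | 11 |

(scatter of a reading: 1.5 percentage points)



1. the flask that comes out highest in amount of side product, in percent of the starting material charged, or "all alike" when all lie within 1.5 percentage points (red / amber / blue / all alike)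
2. side product at the end, in percent of the starting material charged, red
3. side product at the end, in percent of the starting material charged, amber
4. side product at the end, in percent of the starting material charged, blue

How far does a flask with everything together go? East ends short, so I borrow north. North reads 44 % at 1.67 d, which is 3 percentage points above east at that time, and this gap is a reading with its scatter. North ends at 66 %. If the gap holds, blue ends near 63.0 %.

What does a feed cost? The run time less half the feed time is 2.38 d. This is the mean age of the fed charge, the time its portions spend in the flask on average, or its mean residence time. Red and amber share this age and the same ratio of reagent to starting material, 1.10 equiv, so I give them one figure. Drawn straight between its readings at 2.00 d and 2.50 d, north gives 57.2 % at that time, and less the gap that makes 54.2 %.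

Is the mean fair? The ages run from 1.75 d to 3.0 d. North's readings near those ends average 55.0 %, which is 2.2 points under the value at mean age, against a scatter of 1.5 points. So I put blue 8.8 points above the fed flasks, more than the margin.

The forecast also names blue, with its own figures of 65 % for blue, 58 % for amber and 54 % for red: “Feeding changes selectivity little; it only delays.”

The flasks give 62.8 % for blue, 53.6 % for red and 53.4 % for amber.

    starting material + reagent → intermediate + released group (k = 3.40 × 10⁻⁴ M⁻¹ s⁻¹)
    intermediate → side product (k = 9.30 × 10⁻⁶ s⁻¹)
    intermediate ⇌ target (K = 0.720, k = 1.30 × 10⁻⁵ s⁻¹)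

Amber ends with 10 % of its starting material left, blue with 6.9 %. Blue's own curve, drawn straight from 37.6 % at 1.50 d to 62.8 % at 3.00 d, reads 52.4 % at the mean age. The share of blue not yet side product falls from 62.4 % to 37.2 % over those times. Carried on as a first-order fall to a mean age of 7.38 d, it gives 91.8 % side product, and amber read at 8.0 d holds 91.7 %.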